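**Retrosynthetic overview**
1. The chain is cut at its CH2–CH= bond (B-alkyl Suzuki–Miyaura coupling) into ring fragment 17 (C14 alkenyl iodide) and head fragment 24 (C6 vinyl/alkynyl carbinol). The enol acetate comes from the alkyne through an (E)-alkenylboronate, the aldehyde from a CH2OSiEt3 group, and the (R)-quaternary carbinol from a Sharpless epoxidation.
2. Ring A is the only ring (C1 = stereogenic CH, C2(Me)=C3H, C4H2, C5H2, C6 = CMe2). It is closed by forming C6–C1: a tertiary C6–F bond is ionised and the cation is captured by an internal (E)-allylsilane C1=C2–C3(SiMe2Ph) in an anti-SE2′ process that expels PhMe2SiF.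
3. Enabling feature: C1 lies between the quaternary carbon C6 and the C2=C3 alkene, so C6–C1–C2=C3 is the footprint of a tertiary cation added to the γ-carbon of an allylsilane with silicon on C3. The C3–Si bond is absent from the target; it is made on purpose, carries the only stereochemical information, fixes the alkene position and is cleaved in the same step.
4. The acyclic precursor 12 is assembled from simple achiral pieces: fluoro carbamate 3 (lithiation–silaboration sets C3) and aldehyde 8 (via Z-iodoalkene 9), joined by Zweifel olefination.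
5. Order of ring formation: ring A only, in step 7; all later steps elaborate the side chain.

Key step: step 7

Remark on the chemistry: the target SMILES is read as (R) at the acetoxy-bearing quaternary carbon and (S) at the ring carbon, with an E enol acetate and an E trisubstituted chain alkene.

Step 1
Reactants: 1 4-methylpent-4-en-1-ol
Product: 2 4-methylpent-4-en-1-yl N,N-diisopropylcarbamate
Conditions: iPr2NCOCl, Et3N, CH2Cl2, reflux
Reagents that add atoms: N,N-diisopropylcarbamoyl chloride, CC(C)N(C(C)C)C(=O)Cl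
Why: O-carbamoylation of the primary alcohol installs the group that later directs and acidifies the α-oxygenated CH2 position.

Step 2
Reactants: 2 4-methylpent-4-en-1-yl N,N-diisopropylcarbamate
Product: 3 4-fluoro-4-methylpentyl N,N-diisopropylcarbamate
Conditions: HF·pyridine, CH2Cl2, 0 °C (polyethylene flask)
Reagents that add atoms: hydrogen fluoride, F
Why: Markovnikov hydrofluorination (protonation of the 1,1-disubstituted alkene, capture of the tertiary cation by fluoride) stores the future CMe2 ring carbon as a latent cation that should be inert to bases and to organolithium reagents at low temperature.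

Step 3
Reactants: 3 4-fluoro-4-methylpentyl N,N-diisopropylcarbamate
Product: 6 (R)-[4-fluoro-4-methyl-1-(4,4,5,5-tetramethyl-1,3,2-dioxaborolan-2-yl)pentyl]dimethyl(phenyl)silane, via lithiated carbamate 4 (not isolated), via silylboronate complex 5 (not isolated)
Conditions: s-BuLi, (−)-sparteine, Et2O, −78 °C; PhMe2Si–Bpin, −78 °C to reflux
Reagents that add atoms: (dimethylphenylsilyl)boronic acid pinacol ester, C[Si](C)(c1ccccc1)B1OC(C)(C)C(C)(C)O1
Why: Sparteine-mediated Hoppe deprotonation removes the pro-S hydrogen to give configurationally stable 4, which adds to boron with retention, and the Matteson-type 1,2-shift of silicon with inversion and loss of the carbamate (lithiation–borylation with a silylboronate) sets the C–Si stereocentre as (R).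

Step 4
Reactants: 7 5-(trimethylsilyl)pent-4-yn-1-ol
Product: 8 5-(trimethylsilyl)pent-4-ynal
Conditions: TEMPO (cat.), PhI(OAc)2, CH2Cl2, rt
Reagents that add atoms: none
Why: Oxoammonium-catalysed alcohol oxidation stops at the aldehyde and leaves the silylalkyne untouched.

Step 5
Reactants: 8 5-(trimethylsilyl)pent-4-ynal
Product: 9 (Z)-(6-iodohept-5-en-1-yn-1-yl)trimethylsilane
Conditions: [Ph3PEt]I, n-BuLi, THF, rt; I2, −78 °C; NaHMDS, −20 °C; 8, −78 °C
Reagents that add atoms: ethyltriphenylphosphonium iodide, CC[P+](c1ccccc1)(c1ccccc1)c1ccccc1.[I-]; iodine, II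
Why: The Stork–Zhao-type Wittig olefination with the α-iodo ylide is kinetically Z-selective, so iodine ends cis to the chain, which is the geometry that the next step inverts.

Step 6
Reactants: 9 (Z)-(6-iodohept-5-en-1-yn-1-yl)trimethylsilane; 6 (R)-[4-fluoro-4-methyl-1-(4,4,5,5-tetramethyl-1,3,2-dioxaborolan-2-yl)pentyl]dimethyl(phenyl)silane
Product: 12 (5S,6E)-5-[dimethyl(phenyl)silyl]-2-fluoro-2,6-dimethyl-11-(trimethylsilyl)undec-6-en-10-yne, via alkenyllithium 10 (not isolated), via alkenylboronate complex 11 (not isolated)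
Conditions: 9, t-BuLi (2 equiv), Et2O, −78 °C; 6, THF, −78 °C; I2, −78 °C; NaOMe, MeOH, −78 to 0 °C
Reagents that add atoms: none
Why: Zweifel olefination (iodine–lithium exchange with retention, boronate formation, iodine-induced 1,2-migration with retention at the α-silyl carbon, anti elimination) inverts the alkene geometry, so the Z-iodide gives the (E)-allylsilane whose unchanged C–Si centre is now described as (S).

Step 7
Reactants: 12 (5S,6E)-5-[dimethyl(phenyl)silyl]-2-fluoro-2,6-dimethyl-11-(trimethylsilyl)undec-6-en-10-yne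
Product: 14 (S)-trimethyl[4-(2,6,6-trimethylcyclohex-2-en-1-yl)but-1-yn-1-yl]silane, via tertiary carbocation 13 (not isolated)
Conditions: BF3·OEt2 (0.2 equiv), 2,6-di-tert-butyl-4-methylpyridine (0.3 equiv), CH2Cl2, −78 to −40 °C
Reagents that add atoms: none
Why: Proposed new method: BF3 abstracts fluoride from the tertiary C–F bond of 12 to give the dimethylcarbinyl cation 13 (BF4− ion pair), the γ-carbon of the internal (E)-allylsilane attacks it, and BF4− hands fluoride to silicon of the resulting β-silyl cation, so that PhMe2SiF leaves, BF3 is regenerated and the strong Si–F bond drives a proton-free catalytic cycle. The closest known reaction types are the BF3-catalysed tert-alkylation of allylsilanes and silyl enol ethers by tertiary alkyl fluorides, the TiCl4-mediated tert-alkylation of allylsilanes by tert-alkyl chlorides and the allylsilane-terminated cation–olefin cyclisation; new are the intramolecular setting with the silicon-bearing carbon inside the forming ring and its use as the only stereochemical source. The six-membered ring closes in the 6-endo-trig mode, because this places the charge on the tertiary β-silyl carbon, whereas 5-exo closure would give an unstabilised secondary cation beside two quaternary carbons. The new ring stereocentre is controlled by the C–Si stereocentre: in the chair transition state the C–Si bond is pseudoaxial (σ–π overlap and relief of A1,2 strain with the vinylic methyl group) and the cation adds to the alkene face anti to silicon (anti-SE2′), so the (5S,6E)-silane should give the (S)-configured ring carbon while its own stereocentre is erased. The step needs alkene position selectivity, monocyclisation and chemoselective initiation: loss of silicon can only place the alkene between the methyl-bearing carbon and the former C–Si carbon (no exocyclic or tetrasubstituted isomer), desilylation outruns capture by the far less nucleophilic silylalkyne, and a fluorophilic Lewis acid beside a hindered pyridine ionises C–F without the Brønsted acid that would protodesilylate the allylsilane.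

Step 8
Reactants: 14 (S)-trimethyl[4-(2,6,6-trimethylcyclohex-2-en-1-yl)but-1-yn-1-yl]silane
Product: 15 (S)-6-(but-3-yn-1-yl)-1,5,5-trimethylcyclohex-1-ene
Conditions: K2CO3 (cat.), MeOH, rt
Reagents that add atoms: none
Why: Base-catalysed methanolysis of the C(sp)–Si bond (protodesilylation of an alkynylsilane) touches neither the ring alkene nor the allylic stereocentre.

Step 9
Reactants: 15 (S)-6-(but-3-yn-1-yl)-1,5,5-trimethylcyclohex-1-ene
Product: 17 (S)-6-[(E)-4-iodo-3-methylbut-3-en-1-yl]-1,5,5-trimethylcyclohex-1-ene, via alkenylalane 16 (not isolated)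
Conditions: Me3Al, Cp2ZrCl2 (cat.), CH2Cl2, 0 °C to rt; I2, THF, −30 °C
Reagents that add atoms: trimethylaluminium, C[Al](C)C; iodine, II
Why: Negishi Cp2ZrCl2-catalysed carboalumination adds methyl and aluminium syn and regioselectively across the terminal alkyne, and iodinolysis with retention gives the (E)-trisubstituted alkenyl iodide while the hindered ring alkene stays inert.

Step 10
Reactants: 18 2-bromoprop-2-en-1-ol; 19 ethynyl(trimethyl)silane
Product: 20 2-[(trimethylsilyl)ethynyl]prop-2-en-1-ol
Conditions: PdCl2(PPh3)2 (cat.), CuI (cat.), iPr2NH, THF, rt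
Reagents that add atoms: none
Why: Sonogashira coupling of the alkenyl bromide tolerates the free allylic alcohol and gives the cross-conjugated enynol.

Step 11
Reactants: 20 2-[(trimethylsilyl)ethynyl]prop-2-en-1-ol
Product: 21 (R)-{2-[(trimethylsilyl)ethynyl]oxiran-2-yl}methanol
Conditions: Ti(OiPr)4 (cat.), D-(−)-diethyl tartrate (cat.), t-BuOOH, 4 Å MS, CH2Cl2, −20 °C
Reagents that add atoms: tert-butyl hydroperoxide, CC(C)(C)OO
Why: In the Sharpless asymmetric epoxidation the complex of Ti(OiPr)4, tartrate and the bound allylic alkoxide delivers oxygen to one alkene face, and D-(−)-tartrate should give the (R)-epoxy alcohol, which fixes the C–O bond of the later acetoxy-bearing quaternary carbon.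

Step 12
Reactants: 21 (R)-{2-[(trimethylsilyl)ethynyl]oxiran-2-yl}methanol
Product: 22 (S)-triethyl({2-[(trimethylsilyl)ethynyl]oxiran-2-yl}methoxy)silane
Conditions: Et3SiCl, imidazole, CH2Cl2, 0 °C
Reagents that add atoms: chlorotriethylsilane, CC[Si](Cl)(CC)CC
Why: Silylation of the primary alcohol (descriptor change by priority only) gives a triethylsilyl ether that survives the basic steps and can be oxidised directly in the last step.

Step 13
Reactants: 22 (S)-triethyl({2-[(trimethylsilyl)ethynyl]oxiran-2-yl}methoxy)silane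
Product: 24 (R)-3-{[(triethylsilyl)oxy]methyl}-5-(trimethylsilyl)pent-1-en-4-yn-3-ol, via oxidosulfonium betaine 23 (not isolated)
Conditions: Me3SI, n-BuLi, THF, −10 °C to rt
Reagents that add atoms: trimethylsulfonium iodide, C[S+](C)C.[I-]
Why: One-carbon homologation of a terminal epoxide to an allylic alcohol with excess dimethylsulfonium methylide proceeds by SN2 opening at the CH2 terminus to 23 and elimination of dimethyl sulfide, so the C–O bond at the stereocentre is never broken.

Step 14
Reactants: 24 (R)-3-{[(triethylsilyl)oxy]methyl}-5-(trimethylsilyl)pent-1-en-4-yn-3-ol; 17 (S)-6-[(E)-4-iodo-3-methylbut-3-en-1-yl]-1,5,5-trimethylcyclohex-1-ene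
Product: 26 (3R,6E)-7-methyl-3-{[(triethylsilyl)oxy]methyl}-1-(trimethylsilyl)-9-[(1S)-2,6,6-trimethylcyclohex-2-en-1-yl]non-6-en-1-yn-3-ol, via alkylborane 25 (not isolated)
Conditions: 24, 9-BBN-H (2.2 equiv), THF, rt; then 17, Pd(dppf)Cl2 (cat.), Cs2CO3, DMF–H2O, rt
Reagents that add atoms: none
Why: In the B-alkyl Suzuki–Miyaura coupling 9-BBN-H adds anti-Markovnikov to the monosubstituted alkene much faster than to the silylalkyne, and the alkylborane couples with the alkenyl iodide with retention of the E geometry.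

Step 15
Reactants: 26 (3R,6E)-7-methyl-3-{[(triethylsilyl)oxy]methyl}-1-(trimethylsilyl)-9-[(1S)-2,6,6-trimethylcyclohex-2-en-1-yl]non-6-en-1-yn-3-ol
Product: 27 (3R,6E)-7-methyl-3-{[(triethylsilyl)oxy]methyl}-9-[(1S)-2,6,6-trimethylcyclohex-2-en-1-yl]non-6-en-1-yn-3-ol
Conditions: K2CO3 (cat.), MeOH, 0 °C to rt
Reagents that add atoms: none
Why: Methanolysis of the alkynyl C–Si bond is much faster than cleavage of the neopentyl-type triethylsilyl ether, so only the alkyne is unmasked.

Step 16
Reactants: 27 (3R,6E)-7-methyl-3-{[(triethylsilyl)oxy]methyl}-9-[(1S)-2,6,6-trimethylcyclohex-2-en-1-yl]non-6-en-1-yn-3-ol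
Product: 28 (3R,6E)-7-methyl-3-{[(triethylsilyl)oxy]methyl}-9-[(1S)-2,6,6-trimethylcyclohex-2-en-1-yl]non-6-en-1-yn-3-yl acetate
Conditions: Ac2O, DMAP, Et3N, CH2Cl2, rt to 40 °C
Reagents that add atoms: acetic anhydride, CC(=O)OC(C)=O
Why: DMAP-catalysed acetylation esterifies the hindered tertiary propargylic alcohol under non-acidic conditions, so no Meyer–Schuster rearrangement and no loss of the silyl ether is expected.

Step 17
Reactants: 28 (3R,6E)-7-methyl-3-{[(triethylsilyl)oxy]methyl}-9-[(1S)-2,6,6-trimethylcyclohex-2-en-1-yl]non-6-en-1-yn-3-yl acetate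
Product: 29 (1E,3R,6E)-7-methyl-1-(4,4,5,5-tetramethyl-1,3,2-dioxaborolan-2-yl)-3-{[(triethylsilyl)oxy]methyl}-9-[(1S)-2,6,6-trimethylcyclohex-2-en-1-yl]nona-1,6-dien-3-yl acetate
Conditions: HBpin, Cp2ZrHCl (cat.), Et3N (cat.), CH2Cl2, 40 °C
Reagents that add atoms: pinacolborane, B1OC(C)(C)C(C)(C)O1
Why: Cp2ZrHCl-catalysed syn hydroboration of the terminal alkyne places boron on the terminal carbon and gives the (E)-alkenylboronate, while trisubstituted alkenes and esters are inert.

Step 18
Reactants: 29 (1E,3R,6E)-7-methyl-1-(4,4,5,5-tetramethyl-1,3,2-dioxaborolan-2-yl)-3-{[(triethylsilyl)oxy]methyl}-9-[(1S)-2,6,6-trimethylcyclohex-2-en-1-yl]nona-1,6-dien-3-yl acetate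
Product: 30 (1E,3R,6E)-7-methyl-3-{[(triethylsilyl)oxy]methyl}-9-[(1S)-2,6,6-trimethylcyclohex-2-en-1-yl]nona-1,6-diene-1,3-diyl diacetate
Conditions: Cu(OAc)2 (2 equiv), Et3N, 4 Å MS, MeCN, rt
Reagents that add atoms: Cu(OAc)2, CC(=O)[O-].CC(=O)[O-].[Cu+2]
Why: Chan–Lam-type C–O coupling (transmetalation of the alkenylboronate to Cu(OAc)2, then reductive elimination) forms the enol acetate with retention of the E geometry and without an enolate that could expel the neighbouring tertiary acetate.

Step 19
Reactants: 30 (1E,3R,6E)-7-methyl-3-{[(triethylsilyl)oxy]methyl}-9-[(1S)-2,6,6-trimethylcyclohex-2-en-1-yl]nona-1,6-diene-1,3-diyl diacetate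
Product: 31 (1E,3R,6E)-3-formyl-7-methyl-9-[(1S)-2,6,6-trimethylcyclohex-2-en-1-yl]nona-1,6-diene-1,3-diyl diacetate (CNP0244145.1)
Conditions: (COCl)2, DMSO, CH2Cl2, −78 to −30 °C; Et3N, −78 °C to rt
Reagents that add atoms: none
Why: In a Swern oxidation applied directly to the primary triethylsilyl ether the activated sulfonium species cleaves the O–Si bond and the alkoxysulfonium salt collapses to the aldehyde, so no free alcohol capable of 1,2-acetyl migration is ever present.

**Compound list**
1 | 4-methylpent-4-en-1-ol | CC(=C)CCCO | starting material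
2 | 4-methylpent-4-en-1-yl N,N-diisopropylcarbamate | CC(=C)CCCOC(=O)N(C(C)C)C(C)C | intermediate
3 | 4-fluoro-4-methylpentyl N,N-diisopropylcarbamate | CC(C)(F)CCCOC(=O)N(C(C)C)C(C)C | intermediate
4 | (S)-4-fluoro-1-lithio-4-methylpentyl N,N-diisopropylcarbamate (sparteine complex, not isolated) | CC(C)(F)CC[C@H]([Li])OC(=O)N(C(C)C)C(C)C | intermediate
5 | lithium silylboronate complex from 4 and PhMe2Si–Bpin (not isolated) | [Li+].CC(C)(F)CC[C@H]([B-]1([Si](C)(C)c2ccccc2)OC(C)(C)C(C)(C)O1)OC(=O)N(C(C)C)C(C)C | intermediate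
6 | (R)-[4-fluoro-4-methyl-1-(4,4,5,5-tetramethyl-1,3,2-dioxaborolan-2-yl)pentyl]dimethyl(phenyl)silane | CC(C)(F)CC[C@H]([Si](C)(C)c1ccccc1)B1OC(C)(C)C(C)(C)O1 | intermediate
7 | 5-(trimethylsilyl)pent-4-yn-1-ol | OCCCC#C[Si](C)(C)C | starting material
8 | 5-(trimethylsilyl)pent-4-ynal | O=CCCC#C[Si](C)(C)C | intermediate
9 | (Z)-(6-iodohept-5-en-1-yn-1-yl)trimethylsilane | C/C(I)=C/CCC#C[Si](C)(C)C | intermediate
10 | (E)-[7-(trimethylsilyl)hept-2-en-6-yn-2-yl]lithium, lithium cis to the chain (not isolated) | C/C([Li])=C/CCC#C[Si](C)(C)C | intermediate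
11 | lithium alkenylboronate complex from 10 and 6 (not isolated) | [Li+].C/C(=C/CCC#C[Si](C)(C)C)[B-]1(OC(C)(C)C(C)(C)O1)[C@H](CCC(C)(C)F)[Si](C)(C)c1ccccc1 | intermediate
12 | (5S,6E)-5-[dimethyl(phenyl)silyl]-2-fluoro-2,6-dimethyl-11-(trimethylsilyl)undec-6-en-10-yne | CC(C)(F)CC[C@H]([Si](C)(C)c1ccccc1)/C(C)=C/CCC#C[Si](C)(C)C | intermediate
13 | tertiary carbocation from 12 as tetrafluoroborate ion pair (not isolated) | C[C+](C)CC[C@H]([Si](C)(C)c1ccccc1)/C(C)=C/CCC#C[Si](C)(C)C.F[B-](F)(F)F | intermediate
14 | (S)-trimethyl[4-(2,6,6-trimethylcyclohex-2-en-1-yl)but-1-yn-1-yl]silane | C[Si](C)(C)C#CCC[C@@H]1C(C)=CCCC1(C)C | intermediate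
15 | (S)-6-(but-3-yn-1-yl)-1,5,5-trimethylcyclohex-1-ene | C#CCC[C@@H]1C(C)=CCCC1(C)C | intermediate
16 | (E)-dimethyl{2-methyl-4-[(1S)-2,6,6-trimethylcyclohex-2-en-1-yl]but-1-en-1-yl}alane (not isolated) | C[Al](C)/C=C(\C)CC[C@@H]1C(C)=CCCC1(C)C | intermediate
17 | (S)-6-[(E)-4-iodo-3-methylbut-3-en-1-yl]-1,5,5-trimethylcyclohex-1-ene | I/C=C(\C)CC[C@@H]1C(C)=CCCC1(C)C | intermediate
18 | 2-bromoprop-2-en-1-ol | OCC(Br)=C | starting material
19 | ethynyl(trimethyl)silane | C#C[Si](C)(C)C | starting material
20 | 2-[(trimethylsilyl)ethynyl]prop-2-en-1-ol | OCC(=C)C#C[Si](C)(C)C | intermediate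
21 | (R)-{2-[(trimethylsilyl)ethynyl]oxiran-2-yl}methanol | OC[C@]1(C#C[Si](C)(C)C)CO1 | intermediate
22 | (S)-triethyl({2-[(trimethylsilyl)ethynyl]oxiran-2-yl}methoxy)silane | CC[Si](CC)(CC)OC[C@]1(C#C[Si](C)(C)C)CO1 | intermediate
23 | oxidosulfonium betaine from 22 and the ylide (not isolated) | C[S+](C)CC[C@]([O-])(CO[Si](CC)(CC)CC)C#C[Si](C)(C)C | intermediate
24 | (R)-3-{[(triethylsilyl)oxy]methyl}-5-(trimethylsilyl)pent-1-en-4-yn-3-ol | C=C[C@](O)(CO[Si](CC)(CC)CC)C#C[Si](C)(C)C | intermediate
25 | (R)-B-alkyl-9-borabicyclo[3.3.1]nonane from 24 (not isolated) | C[Si](C)(C)C#C[C@@](O)(CO[Si](CC)(CC)CC)CCB1C2CCCC1CCC2 | intermediate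
26 | (3R,6E)-7-methyl-3-{[(triethylsilyl)oxy]methyl}-1-(trimethylsilyl)-9-[(1S)-2,6,6-trimethylcyclohex-2-en-1-yl]non-6-en-1-yn-3-ol | C[Si](C)(C)C#C[C@@](O)(CO[Si](CC)(CC)CC)CC/C=C(\C)CC[C@@H]1C(C)=CCCC1(C)C | intermediate
27 | (3R,6E)-7-methyl-3-{[(triethylsilyl)oxy]methyl}-9-[(1S)-2,6,6-trimethylcyclohex-2-en-1-yl]non-6-en-1-yn-3-ol | C#C[C@@](O)(CO[Si](CC)(CC)CC)CC/C=C(\C)CC[C@@H]1C(C)=CCCC1(C)C | intermediate
28 | (3R,6E)-7-methyl-3-{[(triethylsilyl)oxy]methyl}-9-[(1S)-2,6,6-trimethylcyclohex-2-en-1-yl]non-6-en-1-yn-3-yl acetate | C#C[C@@](OC(C)=O)(CO[Si](CC)(CC)CC)CC/C=C(\C)CC[C@@H]1C(C)=CCCC1(C)C | intermediate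
29 | (1E,3R,6E)-7-methyl-1-(4,4,5,5-tetramethyl-1,3,2-dioxaborolan-2-yl)-3-{[(triethylsilyl)oxy]methyl}-9-[(1S)-2,6,6-trimethylcyclohex-2-en-1-yl]nona-1,6-dien-3-yl acetate | CC1(C)OB(/C=C/[C@@](OC(C)=O)(CO[Si](CC)(CC)CC)CC/C=C(\C)CC[C@@H]2C(C)=CCCC2(C)C)OC1(C)C | intermediate
30 | (1E,3R,6E)-7-methyl-3-{[(triethylsilyl)oxy]methyl}-9-[(1S)-2,6,6-trimethylcyclohex-2-en-1-yl]nona-1,6-diene-1,3-diyl diacetate | CC(=O)O/C=C/[C@@](OC(C)=O)(CO[Si](CC)(CC)CC)CC/C=C(\C)CC[C@@H]1C(C)=CCCC1(C)C | intermediate
31 | (1E,3R,6E)-3-formyl-7-methyl-9-[(1S)-2,6,6-trimethylcyclohex-2-en-1-yl]nona-1,6-diene-1,3-diyl diacetate (CNP0244145.1) | CC(=O)O/C=C/[C@@](C=O)(CC/C=C(\C)CC[C@@H]1C(C)=CCCC1(C)C)OC(C)=O | target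

**Step count**
Total step count: 19.
Longest linear sequence: 13 steps (steps 1, 2, 3, 6, 7, 8, 9, 14, 15, 16, 17, 18, 19).

**Steps most likely to fail**

Step 7 (proposed new method). What may go wrong:
- Chirality transfer may be incomplete through a competing boat transition state.
- The cation may lose a proton, and the acid released may then protodesilylate the allylsilane.
- Fluoride may be lost prematurely while 12 is handled.

The fallback uses only known reaction types, sets out from 7 and comes back at 14. It sets the ring stereocentre directly by lithiation–borylation and closes the same ring by olefin metathesis. Alcohol 7 would be carbamoylated (iPr2NCOCl, Et3N) to 5-(trimethylsilyl)pent-4-yn-1-yl N,N-diisopropylcarbamate F1. Deborylative alkylation of 2,2-bis(pinacolboryl)propane with 4-bromobut-1-ene (NaOtBu, THF) would give the tertiary boronic ester 2-(2-methylhex-5-en-2-yl)-4,4,5,5-tetramethyl-1,3,2-dioxaborolane F2. Deprotonation of F1 with s-BuLi/(+)-sparteine, capture by F2 and 1,2-metallate shift would give (S)-trimethyl[6,6-dimethyl-5-(4,4,5,5-tetramethyl-1,3,2-dioxaborolan-2-yl)dec-9-en-1-yn-1-yl]silane F3. Zweifel olefination with isopropenyllithium (I2, NaOMe) would give (R)-trimethyl[6,6-dimethyl-5-(prop-1-en-2-yl)dec-9-en-1-yn-1-yl]silane F4. Ring-closing metathesis with the second-generation Grubbs catalyst (CH2Cl2, 40 °C), helped by the gem-dimethyl group, would form the C2=C3 bond and deliver 14.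

Step 18. Transmetalation of the hindered alkenylboronate may be slow, so that protodeboronation and oxidative homocoupling overtake C–O bond formation. The fallback sets out from 27 and comes back at 30. It replaces the C–B to C–O coupling by classical enolisation and O-acetylation. Hydroboration of the terminal alkyne of 27 with dicyclohexylborane and oxidation with NaBO3 would give (3R,6E)-3-hydroxy-7-methyl-3-{[(triethylsilyl)oxy]methyl}-9-[(1S)-2,6,6-trimethylcyclohex-2-en-1-yl]non-6-enal F5. Treatment with Ac2O, Et3N and DMAP would acetylate the aldehyde enol, with E favoured by the quaternary neighbour, and then the tertiary alcohol, giving 30. Competing β-elimination is the price of this shorter path.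

Step 3. s-BuLi may attack the tertiary C–F bond (dehydrofluorination) during the long deprotonation, or the 1,2-shift may be sluggish. The fallback sets out from 2 and comes back at 6. It postpones C–F bond formation until after the organolithium chemistry. Deprotonation of 2 with s-BuLi/(−)-sparteine and trapping with PhMe2Si–Bpin would give (R)-dimethyl[4-methyl-1-(4,4,5,5-tetramethyl-1,3,2-dioxaborolan-2-yl)pent-4-en-1-yl](phenyl)silane F6. Radical Markovnikov hydrofluorination of its 1,1-disubstituted alkene (Fe2(C2O4)3, NaBH4, Selectfluor, MeCN–H2O, 0 °C) would give 6. No allylsilane is present yet at that stage.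

**Further compounds**
F1 | step 7 | 5-(trimethylsilyl)pent-4-yn-1-yl N,N-diisopropylcarbamate | CC(C)N(C(C)C)C(=O)OCCCC#C[Si](C)(C)C
F2 | step 7 | 2-(2-methylhex-5-en-2-yl)-4,4,5,5-tetramethyl-1,3,2-dioxaborolane | C=CCCC(C)(C)B1OC(C)(C)C(C)(C)O1
F3 | step 7 | (S)-trimethyl[6,6-dimethyl-5-(4,4,5,5-tetramethyl-1,3,2-dioxaborolan-2-yl)dec-9-en-1-yn-1-yl]silane | C[Si](C)(C)C#CCC[C@@H](C(C)(C)CCC=C)B1OC(C)(C)C(C)(C)O1
F4 | step 7 | (R)-trimethyl[6,6-dimethyl-5-(prop-1-en-2-yl)dec-9-en-1-yn-1-yl]silane | C[Si](C)(C)C#CCC[C@@H](C(C)(C)CCC=C)C(C)=C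
F5 | step 18 | (3R,6E)-3-hydroxy-7-methyl-3-{[(triethylsilyl)oxy]methyl}-9-[(1S)-2,6,6-trimethylcyclohex-2-en-1-yl]non-6-enal | O=CC[C@@](O)(CO[Si](CC)(CC)CC)CC/C=C(\C)CC[C@@H]1C(C)=CCCC1(C)C
F6 | step 3 | (R)-dimethyl[4-methyl-1-(4,4,5,5-tetramethyl-1,3,2-dioxaborolan-2-yl)pent-4-en-1-yl](phenyl)silane | CC(=C)CC[C@H]([Si](C)(C)c1ccccc1)B1OC(C)(C)C(C)(C)O1
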